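## The problem

Target **28** is a cis-fused decalin. Eudesmane numbering is used for the carbocycle throughout: ring A = C1–C5 and C10, ring B = C5–C10. Ring A carries a secondary (2S,3S)-epoxyangelate at C3 next to a tertiary acetate and a methyl group at C4. Ring B carries a ketone at C8 beside the isopropyl-bearing C7, and the angular methyl sits on the quaternary C10.

Of the five ring stereocentres only C10 cannot be corrected once made, so it must be set absolutely and used to relay the others. C5 is epimerisable for as long as C4 is a ketone, and the cis and trans diones are expected to be close in energy, so the cis fusion has to come from a kinetically controlled ring closure. C7 lies next to the C8 carbonyl and can be left to equilibrate once ring A is conformationally locked.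

Both oxygens at C3 and C4 lie on the concave α face, whereas reagents reach ring A from the convex β face. These oxygens are therefore best brought in as carbonyl oxygens, with methyl (C4) and hydride (C3) delivered from the β face. The carbonyl positions C4 and C8 must also be told apart while C3 and C4 are worked on.

The glycidic ester (acid, nucleophiles) and the tertiary acetate beside it (acyl migration, elimination) argue for attaching both esters last, the side chain arriving as the separately made acid **25**.

The feature that invites the key step is that C10 is the fully substituted β-carbon of a ring A enone with its carbonyl at C4, and C9 sits between C10 and the C8 carbonyl exactly as the methylene of a cyclobutanone fused across C5–C10. An enone–allene photoadduct contains this array, and its ring strain can later pay for the opening that builds ring B.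

## Retrosynthesis

**Esters (28 ⇒ 27 ⇒ 20 + 25).** The two acyl C–O bonds are cut first. The acetate goes on last: the axial tertiary C4 hydroxyl does not compete for a Yamaguchi anhydride, so diol **20** can be esterified at C3 alone to give **27**. The reverse order would leave a free hydroxyl beside a tertiary acetate and invite acyl migration. The forward steps need selective acylation of the secondary alcohol and then a mild acetylation that spares the epoxide.

**Side chain (25 ⇒ 23 ⇒ 22 ⇒ 21).** The epoxide C–O bonds are cut back to the Z-alkene of angelyl alcohol **22**, obtained from angelic acid **21**. Epoxidising an angelate ester already on the decalin would have no reliable facial control. A Sharpless epoxidation of **22** sets both epoxide centres by reagent control, and oxidation of epoxy alcohol **23** gives **25**.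

**Ring A oxygenation (20 ⇒ 19 ⇒ 18 ⇒ 17 ⇒ 16 ⇒ 14).** The C4–CH3 bond is cut to a C4 ketone, and the C3–O bond to an enolate oxidation of that ketone. Dihydroxylation of a C3=C4 olefin would place both oxygens on the β face and is rejected. Methyl addition to ketol **16** from the convex face gives **17** with the 4α-hydroxyl. The C3 configuration is then corrected by oxidation to ketol **18** and hydride delivery from the β face (**19**), so the facial outcome of the hydroxylation does not matter. Throughout, C8 is held as the silyl enol ether that the ring-forming step provides in **14**; it is unveiled at the end (**20**), where C7 equilibrates to the equatorial isomer.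

**Ring B (14 ⇒ 11).** The C5–C6 bond is cut as a Michael addition, and the C5–C8 bond is reconnected as an aldol bond, which leads back to cyclobutanol **11**. This trades ring B for a four-membered ring that already holds C9 and C8. Forward, the alkoxide of **11** fragments to enolate **12**, which closes ring B to enolate **13**; silylation gives **14**. The step must be kinetic (cis fusion) and must keep the enolate where it is formed.

**C7–C8 bond (11 ⇒ 10 ⇒ 6 + 7).** The alkenyl group is cut from the carbinol carbon, giving cyclobutanone **6** and bromide **7**, which carries C6, C7 and the isopropyl group in one piece. C4 must be masked as a ketal during this addition: a free 1,3-dione would be deprotonated or opened by retro-Claisen cleavage.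

**C8 carbonyl (6 ⇒ 4 ⇒ 3).** The cyclobutanone oxygen is traced to the exocyclic methylene of **4** (ozonolysis), and the ketal to ketone **3**.

**Four-membered ring (3 ⇒ 1 + 2).** Cutting C9–C10 and C5–C8 gives 3-methylcyclohex-2-enone **1** and allene **2**. Thermal conjugate additions to this β,β-disubstituted enone are poor. The photochemical [2+2] addition forms the quaternary centre readily and fixes the cis relation of C5 and C10. It needs head-to-head regiochemistry and one enone face.

## Roads not taken

**Alternative 1:** Diels–Alder construction of ring B on a quinone.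
- Cut: C5–C6 and C9–C10 together.
- Forward step: 2-methoxy-5-methyl-1,4-benzoquinone **A2** adds at its methyl-bearing double bond to 2-(tert-butyldimethylsilyloxy)-3-isopropylbuta-1,3-diene **A3** under a BINOL–titanium Lewis acid made from TiCl2(OiPr)2, giving adduct **A1**.
- Merits: it is convergent and sets the quaternary C10 and the cis fusion in one step. C8 emerges already masked as a silyl enol ether, and the methoxy enone is a masked 3,4-dione that suits the "oxygens from carbonyls" requirement.
- Weak points: regiochemistry rests on the methoxy group deactivating its own double bond and on the silyloxy terminus outweighing the isopropyl group. The reacting quinone carbon is fully substituted, so reactivity is low. **A1** carries an oxygen at C1 that the target lacks and that must be removed next to a quaternary carbon. C5 lies between two carbonyls and enolises easily.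
- Comparison: catalytic enantioselective quinone Diels–Alder reactions are established, which is better precedent than the chosen key step has for its enantiocontrol. Against that, the chosen plan carries no surplus oxygen, keeps C5 less labile, and needs no deoxygenation.

**Alternative 2:** ring expansion of a hydrindane by α-ketol shift.
- Cut: C4–C5.
- Forward step: the 3-acetyl-3-hydroxy cis-hydrindane **A5**, chelated by Al(OtBu)3, shifts C5 from C3 to the acetyl carbon and gives ketol **A4**.
- Merits: one stereospecific step creates the C4 carbinol with its methyl group and the C3 carbonyl. **A4** is one reduction away from the diol. This does in one step what steps 7–9 of the chosen route do in three, a clear advantage.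
- Weak points: the shift is an equilibrium, and either ring bond (C5 or C2) can migrate. The C4 configuration depends on the chelate geometry and on the configuration of the acyloin carbon, which must itself be made selectively. **A5**, with its quaternary C10, C7 centre and a second ketone beside the acetyl group, has no short entry.
- Comparison: the chosen plan sets against the shorter endgame the fact that ring system and quaternary carbon come in one step from commodity chemicals.

**Alternative 3:** copper-catalysed conjugate methylation with enolate ring closure.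
- Cut: C10–CH3 and C5–C6.
- Forward step: AlMe3 adds to enone **A7** under CuTC (Cu(O2C–C4H3S), monovalent copper thiophene-2-carboxylate) and a chiral phosphoramidite. The enolate, activated with MeLi, displaces the C6 iodide to give **A6**.
- Merits: asymmetric conjugate methylation of 3-substituted cyclohexenones to quaternary centres is well established, again better precedent for enantiocontrol than the chosen key step. No photochemical equipment is needed.
- Weak points: **A7** must be made enantiopure with its C7 centre in an open chain, which costs steps and a separate asymmetric method. The ring closure is a displacement at a β-branched primary iodide by a hindered enolate beside a new quaternary carbon, so proton transfer and elimination compete. **A6** still needs ozonolysis and the same ring A endgame.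
- Comparison: the chosen plan sets C7 by equilibration for free and builds ring B by a strain-driven step, at the price of a less proven enantioselective step at the start.

Key step: step 1

Remark on numbering: the decalin is numbered as a eudesmane (C4 ketone carbon of **1**, C5 its α-carbon, C10 its β-carbon) in all comments.

Assumption: the (S)-prolinol-derived Lewis acid named in step 1 is taken to expose the C2-Si/C3-Si face of **1**, which leads to (1S,6R)-**3**; if induction runs the other way, its (R)-enantiomer is used with no other change.

## Route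

Step 1
Reactants: 1 3-methylcyclohex-2-en-1-one; 2 allene (propa-1,2-diene)
Product: 3 (1S,6R)-6-methyl-8-methylidenebicyclo[4.2.0]octan-2-one
Conditions: 2 (excess), AlBr3-activated (S)-3,3-bis(3,5-dimethylphenyl)-1-(2,4,6-trifluorophenyl)tetrahydro-1H,3H-pyrrolo[1,2-c][1,3,2]oxazaborole (50 mol%), hν (366 nm), CH2Cl2, −75 °C
Reagents that add atoms: none
Why: Proposed new method: the closest known reaction types are the AlBr3–oxazaborolidine-catalysed enantioselective intermolecular [2+2] photocycloaddition of 1 with simple alkenes such as ethylene and the uncatalysed, racemic enone–allene photocycloaddition; their combination is new. Coordination of the Lewis acid to the carbonyl of 1 shifts its absorption to longer wavelength, so 366 nm light excites mainly the complexed enone and the reaction runs through a face-shielded triplet. The triplet adds allene stepwise: the α-carbon C5 bonds to the central allene carbon to give a 1,4-biradical (an allyl radical and a tertiary radical at C10), which after spin inversion collapses by C9–C10 bond formation. The four-membered ring is thus closed by recombination of a 1,4-biradical, and the strain of a trans-fused bicyclo[4.2.0]octanone together with the epimerisable C5–H secures the cis fusion. C10 is set by the catalyst, whose aryl group covers one face of the bound enone so that allene enters at the C2-Si/C3-Si face; C5 follows from C10 through the cis fusion. The step needs head-to-head regiochemistry, which the allyl-radical pathway of triplet enones provides, and enantiofacial discrimination, which rests on selective excitation of the complex at low temperature. Any residue of the minor enantiomer is removed at step 15, where esterification with enantiopure 25 turns it into a separable diastereomer.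

Step 2
Reactants: 3 (1S,6R)-6-methyl-8-methylidenebicyclo[4.2.0]octan-2-one
Product: 4 (1S,6R)-6-methyl-8-methylidenespiro[bicyclo[4.2.0]octane-2,2'-[1,3]dioxolane]
Conditions: Me3SiOCH2CH2OSiMe3, Me3SiOTf (cat.), CH2Cl2, −78 → −20 °C
Reagents that add atoms: 1,2-bis(trimethylsilyloxy)ethane, C[Si](C)(C)OCCO[Si](C)(C)C
Why: Noyori ketalisation, an aprotic silyl-transfer ketal formation at low temperature, chosen so that the β,γ-placed exocyclic alkene does not migrate; no stereocentre is touched.

Step 3
Reactants: 4 (1S,6R)-6-methyl-8-methylidenespiro[bicyclo[4.2.0]octane-2,2'-[1,3]dioxolane]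
Product: 6 (1R,6R)-6-methylspiro[bicyclo[4.2.0]octane-2,2'-[1,3]dioxolan]-8-one, via spiro ozonide 5 (not isolated)
Conditions: O3, CH2Cl2, −78 °C; then PPh3, −78 °C → rt
Reagents that add atoms: ozone, [O-][O+]=O
Why: Ozonolysis (Criegee mechanism) of the 1,1-disubstituted alkene with reductive work-up. The ketal carbon bears no hydrogen and is inert to ozone, and with C4 masked the product is a simple cyclobutanone, not a 1,3-dione prone to retro-Claisen opening.

Step 4
Reactants: 6 (1R,6R)-6-methylspiro[bicyclo[4.2.0]octane-2,2'-[1,3]dioxolan]-8-one; 7 2-bromo-3-methylbut-1-ene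
Product: 10 (1R,6R,8S)-6-methyl-8-(3-methylbut-1-en-2-yl)spiro[bicyclo[4.2.0]octane-2,2'-[1,3]dioxolan]-8-ol, via 3-methylbut-1-en-2-yllithium 8 (not isolated), via dichloro(3-methylbut-1-en-2-yl)cerium 9 (not isolated)
Conditions: 7, t-BuLi (2 equiv), Et2O, −78 °C; CeCl3, THF, −78 °C; then 6, −78 °C; aq. NH4Cl
Reagents that add atoms: none
Why: Bromine–lithium exchange and transmetalation give a weakly basic organocerium reagent that adds 1,2 to the strained, enolisable cyclobutanone. Attack is expected from the exo face, away from the neighbouring dioxolane; the configuration of the new carbinol centre is of no consequence because C8 becomes trigonal again in step 6.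

Step 5
Reactants: 10 (1R,6R,8S)-6-methyl-8-(3-methylbut-1-en-2-yl)spiro[bicyclo[4.2.0]octane-2,2'-[1,3]dioxolan]-8-ol
Product: 11 (1R,6R,8S)-8-hydroxy-6-methyl-8-(3-methylbut-1-en-2-yl)bicyclo[4.2.0]octan-2-one
Conditions: pyridinium p-toluenesulfonate (cat.), acetone/H2O, rt → 40 °C
Reagents that add atoms: water, O
Why: Acid-catalysed ketal hydrolysis with a weak pyridinium acid; at this acidity the 1,1-disubstituted alkene is not protonated, so ring expansion or ionisation of the alkenylcyclobutanol is not expected. The strained ketol should be taken into step 6 at once, without chromatography.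

Step 6
Reactants: 11 (1R,6R,8S)-8-hydroxy-6-methyl-8-(3-methylbut-1-en-2-yl)bicyclo[4.2.0]octan-2-one
Product: 14 (4aR,8aS)-6-[(tert-butyldimethylsilyl)oxy]-4a-methyl-7-(propan-2-yl)-3,4,4a,5,8,8a-hexahydronaphthalen-1(2H)-one, via ring-opened potassium enolate 12 (not isolated), via potassium C8 enolate 13 (not isolated)
Conditions: KN(SiMe3)2 (1.05 equiv), THF, −78 → −30 °C; then t-BuMe2SiOTf, −78 °C
Reagents that add atoms: tert-butyldimethylsilyl trifluoromethanesulfonate, CC(C)(C)[Si](C)(C)OS(=O)(=O)C(F)(F)F
Why: Anionic retro-aldol fragmentation, intramolecular Michael addition and O-silylation in one flask: the potassium alkoxide of 11 breaks the C5–C8 bond with release of cyclobutane strain to give enolate 12, whose C5 adds to the methylene terminus C6 of the new enone in a 6-endo-trig closure of ring B. C5 is attacked on the face opposite the angular methyl through a chair-like transition state, so the cis ring fusion arises under kinetic control. Enolate 13 exists only at C7–C8, and silylation at −78 °C preserves this distinction between the C8 and C4 carbonyls for the following steps.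

Step 7
Reactants: 14 (4aR,8aS)-6-[(tert-butyldimethylsilyl)oxy]-4a-methyl-7-(propan-2-yl)-3,4,4a,5,8,8a-hexahydronaphthalen-1(2H)-one
Product: 16 (4aR,8aS)-6-[(tert-butyldimethylsilyl)oxy]-2-hydroxy-4a-methyl-7-(propan-2-yl)-3,4,4a,5,8,8a-hexahydronaphthalen-1(2H)-one (both epimers at the carbinol carbon C3), via potassium C3 enolate 15 (not isolated)
Conditions: KN(SiMe3)2, THF, −78 °C; then 3-phenyl-2-(phenylsulfonyl)oxaziridine, −78 °C; aq. NH4Cl
Reagents that add atoms: 3-phenyl-2-(phenylsulfonyl)oxaziridine, O=S(=O)(c1ccccc1)N1OC1c1ccccc1
Why: Enolate hydroxylation with an N-sulfonyloxaziridine (Davis oxidation): kinetic deprotonation occurs at the C3 methylene, not at the hindered C5 methine, and the silyl enol ether is inert at −78 °C. The C3 configuration is not relied on, since both epimers converge on ketone 18 in step 9.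

Step 8
Reactants: 16 (4aR,8aS)-6-[(tert-butyldimethylsilyl)oxy]-2-hydroxy-4a-methyl-7-(propan-2-yl)-3,4,4a,5,8,8a-hexahydronaphthalen-1(2H)-one (both C3 epimers)
Product: 17 (1S,4aR,8aS)-6-[(tert-butyldimethylsilyl)oxy]-1,4a-dimethyl-7-(propan-2-yl)-1,2,3,4,4a,5,8,8a-octahydronaphthalene-1,2-diol (both C3 epimers)
Conditions: MeMgBr (4 equiv), THF, −78 → 0 °C
Reagents that add atoms: methylmagnesium bromide, C[Mg]Br
Why: Grignard 1,2-addition after deprotonation of the hydroxyl. Ring B closes the α face of C4 (C9 lies syn-axial to that approach), so methyl enters from the convex β face and the carbonyl oxygen becomes the axial 4α-hydroxyl; the C8 carbonyl is protected as its enol ether.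

Step 9
Reactants: 17 (1S,4aR,8aS)-6-[(tert-butyldimethylsilyl)oxy]-1,4a-dimethyl-7-(propan-2-yl)-1,2,3,4,4a,5,8,8a-octahydronaphthalene-1,2-diol (both C3 epimers)
Product: 18 (1S,4aR,8aS)-6-[(tert-butyldimethylsilyl)oxy]-1-hydroxy-1,4a-dimethyl-7-(propan-2-yl)-3,4,4a,5,8,8a-hexahydronaphthalen-2(1H)-one
Conditions: SO3·pyridine, Me2SO, i-Pr2NEt, CH2Cl2, 0 °C
Reagents that add atoms: none
Why: Parikh–Doering oxidation of the secondary alcohol; activated dimethyl sulfoxide does not cleave the glycol and leaves the tertiary alcohol and the silyl enol ether alone. Both C3 epimers give the same ketol.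

Step 10
Reactants: 18 (1S,4aR,8aS)-6-[(tert-butyldimethylsilyl)oxy]-1-hydroxy-1,4a-dimethyl-7-(propan-2-yl)-3,4,4a,5,8,8a-hexahydronaphthalen-2(1H)-one
Product: 19 (1S,2R,4aR,8aS)-6-[(tert-butyldimethylsilyl)oxy]-1,4a-dimethyl-7-(propan-2-yl)-1,2,3,4,4a,5,8,8a-octahydronaphthalene-1,2-diol
Conditions: NaBH4, MeOH/THF, −40 °C
Reagents that add atoms: none
Why: Borohydride reduction of the cyclohexanone. With C4 quaternary, ring A sits in the chair that keeps the C4 and C10 methyl groups apart; hydride then adds axially from the open β face, anti to the axial 4α-hydroxyl, and gives the equatorial 3α-alcohol, that is the cis-diol.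

Step 11
Reactants: 19 (1S,2R,4aR,8aS)-6-[(tert-butyldimethylsilyl)oxy]-1,4a-dimethyl-7-(propan-2-yl)-1,2,3,4,4a,5,8,8a-octahydronaphthalene-1,2-diol
Product: 20 (3R,4aS,5S,6R,8aR)-5,6-dihydroxy-5,8a-dimethyl-3-(propan-2-yl)octahydronaphthalen-2(1H)-one
Conditions: Bu4NF, THF, 0 °C; then K2CO3, MeOH, rt
Reagents that add atoms: none
Why: Fluoride cleavage of the silyl enol ether returns the C8 ketone, and base equilibrates C7. In the locked ring system an axial 7α-isopropyl group would clash with C4, so the equatorial 7β-epimer should form essentially alone; C5 is no longer epimerisable.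

Step 12
Reactants: 21 angelic acid, (2Z)-2-methylbut-2-enoic acid
Product: 22 angelyl alcohol, (2Z)-2-methylbut-2-en-1-ol
Conditions: LiAlH4, Et2O, 0 °C
Reagents that add atoms: none
Why: Hydride reduction of the carboxylic acid to the allylic alcohol at low temperature, where the trisubstituted Z-alkene is neither isomerised nor reduced.

Step 13
Reactants: 22 angelyl alcohol, (2Z)-2-methylbut-2-en-1-ol
Product: 23 [(2R,3S)-2,3-dimethyloxiran-2-yl]methanol
Conditions: Ti(OiPr)4 (cat.), D-(−)-diethyl tartrate (cat.), t-BuOOH, 4 Å molecular sieves, CH2Cl2, −20 °C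
Reagents that add atoms: tert-butyl hydroperoxide, CC(C)(C)OO
Why: Sharpless asymmetric epoxidation. D-(−)-tartrate, the antipode of the ligand that converts geraniol into its (2S,3S)-epoxide, delivers oxygen to the face that gives the 2R centre, and the Z geometry is carried over stereospecifically into the cis relation of the hydroxymethyl group and the C3 methyl group.

Step 14
Reactants: 23 [(2R,3S)-2,3-dimethyloxiran-2-yl]methanol
Product: 25 (2S,3S)-2,3-dimethyloxirane-2-carboxylic acid, via epoxy aldehyde 24 (not isolated)
Conditions: RuCl3 (cat.), NaIO4, MeCN/EtOAc/H2O, 0 °C → rt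
Reagents that add atoms: water, O
Why: RuO4-catalysed oxidation (RuCl3/NaIO4) of the primary alcohol through the aldehyde hydrate to the acid, a standard conversion of 2,3-epoxy alcohols that leaves the epoxide intact. The change of the C2 descriptor from R to S reflects only the higher priority of the carboxyl group.

Step 15
Reactants: 20 (3R,4aS,5S,6R,8aR)-5,6-dihydroxy-5,8a-dimethyl-3-(propan-2-yl)octahydronaphthalen-2(1H)-one; 25 (2S,3S)-2,3-dimethyloxirane-2-carboxylic acid
Product: 27 (1S,2R,4aR,7R,8aS)-1-hydroxy-1,4a-dimethyl-6-oxo-7-(propan-2-yl)decahydronaphthalen-2-yl (2S,3S)-2,3-dimethyloxirane-2-carboxylate, via mixed anhydride 26 (not isolated)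
Conditions: 25, 2,4,6-Cl3C6H2COCl, Et3N, THF, rt; then 20, DMAP (cat.), toluene, rt
Reagents that add atoms: none
Why: Yamaguchi esterification: the mixed anhydride acylates the equatorial secondary C3 hydroxyl, while the axial tertiary C4 hydroxyl does not react under these conditions. An ester formed from any minor enantiomer of the decalin is a diastereomer and is removed here.

Step 16
Reactants: 27 (1S,2R,4aR,7R,8aS)-1-hydroxy-1,4a-dimethyl-6-oxo-7-(propan-2-yl)decahydronaphthalen-2-yl (2S,3S)-2,3-dimethyloxirane-2-carboxylate
Product: 28 (1S,2R,4aR,7R,8aS)-1-(acetyloxy)-1,4a-dimethyl-6-oxo-7-(propan-2-yl)decahydronaphthalen-2-yl (2S,3S)-2,3-dimethyloxirane-2-carboxylate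
Conditions: Ac2O, DMAP, Et3N, CH2Cl2, 40 °C
Reagents that add atoms: acetic anhydride, CC(=O)OC(C)=O
Why: DMAP-catalysed acylation (Steglich conditions) of the remaining tertiary alcohol. The epoxy ester, the ketone and the C7 centre, already at its thermodynamic configuration, should tolerate the mildly basic medium.

## Compound list

1 | 3-methylcyclohex-2-en-1-one | CC1=CC(=O)CCC1 | starting material
2 | allene (propa-1,2-diene) | C=C=C | starting material
3 | (1S,6R)-6-methyl-8-methylidenebicyclo[4.2.0]octan-2-one (cis-fused) | O=C1CCC[C@]2(C)CC(=C)[C@@H]21 | intermediate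
4 | (1S,6R)-6-methyl-8-methylidenespiro[bicyclo[4.2.0]octane-2,2'-[1,3]dioxolane] | O1CCOC12CCC[C@]3(C)CC(=C)[C@@H]32 | intermediate
5 | spiro ozonide of 4 (1,2,4-trioxolane spiro-fused at C8 of the bicycle, both spiro epimers) | O1CCOC12CCC[C@]3(C)CC4(OOCO4)[C@@H]32 | intermediate (not isolated)
6 | (1R,6R)-6-methylspiro[bicyclo[4.2.0]octane-2,2'-[1,3]dioxolan]-8-one | O1CCOC12CCC[C@]3(C)CC(=O)[C@@H]32 | intermediate
7 | 2-bromo-3-methylbut-1-ene | C=C(Br)C(C)C | starting material
8 | 3-methylbut-1-en-2-yllithium | [Li]C(=C)C(C)C | intermediate (not isolated)
9 | dichloro(3-methylbut-1-en-2-yl)cerium | Cl[Ce](Cl)C(=C)C(C)C | intermediate (not isolated)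
10 | (1R,6R,8S)-6-methyl-8-(3-methylbut-1-en-2-yl)spiro[bicyclo[4.2.0]octane-2,2'-[1,3]dioxolan]-8-ol (alkenyl group exo, cis to C5–H and the angular methyl) | O1CCOC12CCC[C@]3(C)C[C@@](O)(C(=C)C(C)C)[C@@H]32 | intermediate
11 | (1R,6R,8S)-8-hydroxy-6-methyl-8-(3-methylbut-1-en-2-yl)bicyclo[4.2.0]octan-2-one | O=C1CCC[C@]2(C)C[C@@](O)(C(=C)C(C)C)[C@@H]21 | intermediate
12 | potassium (3R)-3-methyl-3-(4-methyl-3-methylidene-2-oxopentyl)cyclohex-1-en-1-olate | [K+].[O-]C1=C[C@@](C)(CC(=O)C(=C)C(C)C)CCC1 | intermediate (not isolated)
13 | potassium C7=C8 enolate of the cis-fused (5S,10R)-7-isopropyl-10-methyldecalin-4,8-dione (eudesmane numbering) | O=C1CCC[C@]2(C)CC([O-])=C(C(C)C)C[C@@H]21.[K+] | intermediate (not isolated)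
14 | (4aR,8aS)-6-[(tert-butyldimethylsilyl)oxy]-4a-methyl-7-(propan-2-yl)-3,4,4a,5,8,8a-hexahydronaphthalen-1(2H)-one (cis-fused; C4 ketone, C8 silyl enol ether) | O=C1CCC[C@]2(C)CC(O[Si](C)(C)C(C)(C)C)=C(C(C)C)C[C@@H]21 | intermediate
15 | potassium C3=C4 enolate of 14 | [K+].[O-]C1=CCC[C@]2(C)CC(O[Si](C)(C)C(C)(C)C)=C(C(C)C)C[C@@H]21 | intermediate (not isolated)
16 | (4aR,8aS)-6-[(tert-butyldimethylsilyl)oxy]-2-hydroxy-4a-methyl-7-(propan-2-yl)-3,4,4a,5,8,8a-hexahydronaphthalen-1(2H)-one (both epimers at C3, the carbinol carbon) | O=C1C(O)CC[C@]2(C)CC(O[Si](C)(C)C(C)(C)C)=C(C(C)C)C[C@@H]21 | intermediate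
17 | (1S,4aR,8aS)-6-[(tert-butyldimethylsilyl)oxy]-1,4a-dimethyl-7-(propan-2-yl)-1,2,3,4,4a,5,8,8a-octahydronaphthalene-1,2-diol (4α-OH, 4β-CH3; both C3 epimers) | O[C@]1(C)C(O)CC[C@]2(C)CC(O[Si](C)(C)C(C)(C)C)=C(C(C)C)C[C@@H]21 | intermediate
18 | (1S,4aR,8aS)-6-[(tert-butyldimethylsilyl)oxy]-1-hydroxy-1,4a-dimethyl-7-(propan-2-yl)-3,4,4a,5,8,8a-hexahydronaphthalen-2(1H)-one (C3 ketone, 4α-OH) | O[C@]1(C)C(=O)CC[C@]2(C)CC(O[Si](C)(C)C(C)(C)C)=C(C(C)C)C[C@@H]21 | intermediate
19 | (1S,2R,4aR,8aS)-6-[(tert-butyldimethylsilyl)oxy]-1,4a-dimethyl-7-(propan-2-yl)-1,2,3,4,4a,5,8,8a-octahydronaphthalene-1,2-diol (3α,4α-cis-diol) | O[C@]1(C)[C@H](O)CC[C@]2(C)CC(O[Si](C)(C)C(C)(C)C)=C(C(C)C)C[C@@H]21 | intermediate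
20 | (3R,4aS,5S,6R,8aR)-5,6-dihydroxy-5,8a-dimethyl-3-(propan-2-yl)octahydronaphthalen-2(1H)-one (3α,4α-diol, 7β-isopropyl, C8 ketone) | O[C@]1(C)[C@H](O)CC[C@]2(C)CC(=O)[C@@H](C(C)C)C[C@@H]21 | intermediate
21 | angelic acid, (2Z)-2-methylbut-2-enoic acid | C/C=C(/C)C(=O)O | starting material
22 | angelyl alcohol, (2Z)-2-methylbut-2-en-1-ol | C/C=C(/C)CO | intermediate
23 | [(2R,3S)-2,3-dimethyloxiran-2-yl]methanol | OC[C@@]1(C)O[C@H]1C | intermediate
24 | (2S,3S)-2,3-dimethyloxirane-2-carbaldehyde | O=C[C@@]1(C)O[C@H]1C | intermediate (not isolated)
25 | (2S,3S)-2,3-dimethyloxirane-2-carboxylic acid | OC(=O)[C@@]1(C)O[C@H]1C | intermediate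
26 | (2S,3S)-2,3-dimethyloxirane-2-carboxylic 2,4,6-trichlorobenzoic anhydride | O=C(OC(=O)[C@@]1(C)O[C@H]1C)c1c(Cl)cc(Cl)cc1Cl | intermediate (not isolated)
27 | (1S,2R,4aR,7R,8aS)-1-hydroxy-1,4a-dimethyl-6-oxo-7-(propan-2-yl)decahydronaphthalen-2-yl (2S,3S)-2,3-dimethyloxirane-2-carboxylate | O[C@]1(C)[C@H](OC(=O)[C@@]2(C)O[C@H]2C)CC[C@]2(C)CC(=O)[C@@H](C(C)C)C[C@@H]21 | intermediate
28 | (1S,2R,4aR,7R,8aS)-1-(acetyloxy)-1,4a-dimethyl-6-oxo-7-(propan-2-yl)decahydronaphthalen-2-yl (2S,3S)-2,3-dimethyloxirane-2-carboxylate (CNP0221066.1) | CC(=O)O[C@]1(C)[C@H](OC(=O)[C@@]2(C)O[C@H]2C)CC[C@]2(C)CC(=O)[C@@H](C(C)C)C[C@@H]21 | target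

## Step count and least certain steps

Total step count: 16. Longest linear sequence: 13 steps (steps 1–11, 15 and 16, from 1). The acid arm (steps 12–14) has 3 steps.

**Step 1 (key step, proposed new method).** The most likely failure is insufficient enantiofacial discrimination. Allene is small and linear and offers little steric contact with the catalyst, and any light absorbed by uncomplexed 1 gives racemic adduct. A second concern is Lewis-acid-induced oligomerisation of allene, which would deplete the catalyst. Fallback (known chemistry): 1 and 2 are irradiated without Lewis acid (Pyrex-filtered light, CH2Cl2, −78 °C). This racemic head-to-head photocycloaddition gives 3 together with its enantiomer (1R,6S)-6-methyl-8-methylidenebicyclo[4.2.0]octan-2-one F1. The two are separated by preparative chromatography on a chiral stationary phase, and 3 re-enters the route at step 2.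

**Step 6.** The most likely failure is proton exchange between enolate 13 and the newly formed C4 ketone before the hindered, tetrasubstituted enolate is silylated. This would move the enolate into ring A, blur the C4/C8 distinction and epimerise C5. Fallback: drop the enolate trap and rely on chemoselection, starting from 11.
- The same base treatment is quenched with acetic acid at −78 °C to give the cis-fused dione F2 (C7 epimers).
- Kinetic deprotonation with LiN(i-Pr)2 (one equivalent) at the unhindered C3 methylene and oxaziridine oxidation give the hydroxy dione F3.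
- MeMgBr at −78 °C adds to the chelating ketol carbonyl in preference to the C8 carbonyl, which is flanked by the isopropyl-bearing C7 and the neopentyl C9. Brief K2CO3/MeOH then settles C7 and gives the diol ketone F4.
- Parikh–Doering oxidation gives the ketol dione F5, and NaBH4 at −78 °C reduces the activated ketol carbonyl first, returning to the route at 20.

**Step 5.** The most likely failure is premature retro-aldol opening of 11 during hydrolysis or isolation. It is a strained β-hydroxy ketone of the de Mayo type with its hydroxyl syn to the C4 carbonyl, and the open diketone would no longer give the C5 enolate regiospecifically. Fallback: keep the hydroxyl silylated until a base-free trigger is applied. From 10, Et3SiOTf/2,6-lutidine gives the triethylsilyl ether F6. Ketal hydrolysis as in step 5 gives the β-silyloxy ketone F7, which cannot fragment. Anhydrous fluoride (tris(dimethylamino)sulfonium difluorotrimethylsilicate, THF, −78 °C) then releases the alkoxide, the retro-aldol/Michael sequence runs as in step 6, and t-BuMe2SiOTf traps the enolate, returning to the route at 14.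

**Step 8.** The most likely failure is proton abstraction by the Grignard reagent, or base-induced acyloin transposition of the magnesium alkoxide of the free ketol, competing with addition to a hindered carbonyl. Fallback: mask the hydroxyl and use a less basic nucleophile. From 16, Me3SiCl/imidazole gives the trimethylsilyl ether F8. MeLi/CeCl3 (organocerium addition, THF, −78 °C) gives the carbinol F9. K2CO3/MeOH at 0 °C removes the trimethylsilyl group while the hindered silyl enol ether stays, returning to the route at 17.

**Step 16.** The most likely failure is slow acylation of the axial tertiary hydroxyl, which is flanked by the C3 ester and syn-axial to C9. Forcing conditions would invite elimination or attack on the epoxide. Fallback: deliver the acetyl group intramolecularly before the side chain is attached. From 20, MeC(OMe)3 with pyridinium p-toluenesulfonate gives the cyclic orthoacetate F10. Mild aqueous acetic acid opens it with the usual preference for axial ester and equatorial alcohol, giving the tertiary acetate F11 with the C3 hydroxyl free. Esterification of F11 with 25 under the conditions of step 15 then gives 28 directly.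

## Further compounds

F1 | step 1 | (1R,6S)-6-methyl-8-methylidenebicyclo[4.2.0]octan-2-one (enantiomer of 3) | O=C1CCC[C@@]2(C)CC(=C)[C@H]21
F2 | step 6 | cis-fused (5S,10R)-7-isopropyl-10-methyldecalin-4,8-dione (eudesmane numbering; C7 epimers) | O=C1CCC[C@]2(C)CC(=O)C(C(C)C)C[C@@H]21
F3 | step 6 | 3-hydroxy derivative of F2 (C3 and C7 epimers) | O=C1C(O)CC[C@]2(C)CC(=O)C(C(C)C)C[C@@H]21
F4 | step 6 | (4S,5S,7R,10R)-3,4-dihydroxy-7-isopropyl-4,10-dimethyl-cis-decalin-8-one (eudesmane numbering; C3 epimers) | O[C@]1(C)C(O)CC[C@]2(C)CC(=O)[C@@H](C(C)C)C[C@@H]21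
F5 | step 6 | (4S,5S,7R,10R)-4-hydroxy-7-isopropyl-4,10-dimethyl-cis-decalin-3,8-dione (eudesmane numbering) | O[C@]1(C)C(=O)CC[C@]2(C)CC(=O)[C@@H](C(C)C)C[C@@H]21
F6 | step 5 | triethylsilyl ether of 10, (1R,6R,8S)-configured | O1CCOC12CCC[C@]3(C)C[C@@](O[Si](CC)(CC)CC)(C(=C)C(C)C)[C@@H]32
F7 | step 5 | (1R,6R,8S)-6-methyl-8-(3-methylbut-1-en-2-yl)-8-[(triethylsilyl)oxy]bicyclo[4.2.0]octan-2-one | O=C1CCC[C@]2(C)C[C@@](O[Si](CC)(CC)CC)(C(=C)C(C)C)[C@@H]21
F8 | step 8 | trimethylsilyl ether of 16 (C3 epimers) | O=C1C(O[Si](C)(C)C)CC[C@]2(C)CC(O[Si](C)(C)C(C)(C)C)=C(C(C)C)C[C@@H]21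
F9 | step 8 | C3-O-trimethylsilyl ether of 17 (C3 epimers) | O[C@]1(C)C(O[Si](C)(C)C)CC[C@]2(C)CC(O[Si](C)(C)C(C)(C)C)=C(C(C)C)C[C@@H]21
F10 | step 16 | cyclic orthoacetate (2-methoxy-2-methyl-1,3-dioxolane) spanning O3 and O4 of 20 (both epimers at the orthoester carbon) | COC1(C)O[C@]2(C)[C@H](O1)CC[C@]3(C)CC(=O)[C@@H](C(C)C)C[C@@H]32
F11 | step 16 | (3R,4S,5S,7R,10R)-4-acetoxy-3-hydroxy-7-isopropyl-4,10-dimethyl-cis-decalin-8-one (eudesmane numbering) | CC(=O)O[C@]1(C)[C@H](O)CC[C@]2(C)CC(=O)[C@@H](C(C)C)C[C@@H]21
A1 | alternative 1 | cis-fused Diels–Alder adduct: 3-methoxy-2-ene-1,4-dione with C10 methyl, C7 isopropyl and C8 tert-butyldimethylsilyl enol ether (eudesmane numbering; configuration as in the SMILES) | O=C1C(OC)=CC(=O)[C@]2(C)CC(O[Si](C)(C)C(C)(C)C)=C(C(C)C)C[C@@H]21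
A2 | alternative 1 | 2-methoxy-5-methyl-1,4-benzoquinone | COC1=CC(=O)C(C)=CC1=O
A3 | alternative 1 | 2-(tert-butyldimethylsilyloxy)-3-isopropylbuta-1,3-diene | C=C(O[Si](C)(C)C(C)(C)C)C(=C)C(C)C
A4 | alternative 2 | cis-decalin 4α-hydroxy-4β-methyl-3,8-dione with 7β-isopropyl and 10β-methyl (eudesmane numbering) | O[C@]1(C)C(=O)CC[C@]2(C)CC(=O)[C@@H](C(C)C)C[C@@H]21
A5 | alternative 2 | 3-acetyl-3-hydroxy cis-hydrindane precursor (five-membered ring A; configuration as in the SMILES) | CC(=O)[C@@]1(O)CC[C@]2(C)CC(=O)[C@@H](C(C)C)C[C@@H]21
A6 | alternative 3 | cis-decalin-4-one with C10 methyl, C7 isopropyl and C8 exocyclic methylene (eudesmane numbering) | O=C1CCC[C@]2(C)CC(=C)[C@@H](C(C)C)C[C@@H]21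
A7 | alternative 3 | 3-[(3R)-3-(iodomethyl)-4-methyl-2-methylidenepentyl]cyclohex-2-en-1-one | O=C1CCCC(CC(=C)[C@@H](C(C)C)CI)=C1
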